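**Retrosynthetic overview** (chain numbered C1 = CO2H, C2 = CHMe, C5 = CH bearing the furan, C7=C8 = prenyl olefin)

1. C2–H, last stereocentre: target ⇐ its bis-MOM ether ⇐ the (E)-2-methyl-2-enoic acid, by ligand-controlled hydrogenation with Ru(OAc)2[(R)-H8-BINAP].
2. C7=C8: prenyl arm ⇐ CH2CHO arm, by Wittig isopropylidenation.
3. C4–C5, first stereocentre, metal-free key step: aldehyde-acid ⇐ β-(3-furyl)acrolein + the bis(silyl) dienediolate of tiglic acid, by iminium-catalysed vinylogous Mukaiyama–Michael addition.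
4. Furan C4–C bond: enal ⇐ 4-bromo-2-arylfuran, by Br/Li exchange and vinylogous formylation.
5. Ring order: no ring is built; the benzene ring (hydroquinone bis-MOM ether) and the furan ring (2,4-dibromofuran) are bought and joined first by Negishi coupling at furan C2.

Assumption: CIP analysis of the SMILES gives (2R,5R); 1,4-bis(methoxymethoxy)benzene is taken as a catalogue compound.

**Step 1**
Reactants: 1 1,4-bis(methoxymethoxy)benzene; 2 2,4-dibromofuran
Product: 5 2-[2,5-bis(methoxymethoxy)phenyl]-4-bromofuran, via aryllithium 3 (not isolated), via arylzinc chloride 4 (not isolated)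
Conditions: n-BuLi (1.1 equiv), THF, 0 °C, 1 h; ZnCl2 (1.2 equiv), 0 °C → rt; then 2 (0.9 equiv), Pd(PPh3)4 (3 mol %), THF, 50 °C
Reagents that add atoms: none
Why: MOM-directed ortho-lithiation (all four ring C–H positions of 1 are equivalent) and Li-to-Zn exchange give arylzinc 4, which in a Negishi coupling reacts only at the α-bromide of 2 because zerovalent palladium inserts fastest into the C–Br bond next to the ring oxygen, leaving the β-bromide for step 2.

**Step 2**
Reactants: 5 2-[2,5-bis(methoxymethoxy)phenyl]-4-bromofuran; 6 (E)-3-(dimethylamino)prop-2-enal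
Product: 9 (E)-3-{5-[2,5-bis(methoxymethoxy)phenyl]furan-3-yl}prop-2-enal, via 3-furyllithium 7 (not isolated), via lithium alkoxide adduct 8 (not isolated)
Conditions: n-BuLi (1.05 equiv), THF, −78 °C, 15 min; 6 (1.3 equiv), −78 → −20 °C; then 1 M aq. HCl, 0 °C, 30 min
Reagents that add atoms: water, O
Why: Bromine–lithium exchange at −78 °C outruns MOM-directed lithiation and keeps the 3-furyllithium from migrating to the α-position, 1,2-addition to the vinylogous formamide 6 gives alkoxide 8, and acid work-up expels dimethylamine to leave the E-enal (vinylogous Bouveault-type formylation), the aldehyde oxygen being delivered by water.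

**Step 3**
Reactants: 10 tiglic acid, (E)-2-methylbut-2-enoic acid
Product: 12 1,1-bis(tert-butyldimethylsilyloxy)-2-methylbuta-1,3-diene, via dilithium dienediolate 11 (not isolated)
Conditions: LiN(i-Pr)2 (2.2 equiv), THF, −78 → 0 °C; TBSCl (2.3 equiv), DMPU, −78 °C → rt; pentane, filtration, bulb-to-bulb distillation
Reagents that add atoms: tert-butyldimethylsilyl chloride, CC(C)(C)[Si](C)(C)Cl
Why: Two equivalents of amide base remove the carboxyl proton and a γ-methyl proton of tiglic acid, and O,O-silylation of the resulting dienediolate (the standard route to bis(silyl) ketene acetals) gives a diene whose two identical silyloxy groups leave no ketene-acetal E/Z isomerism.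

**Step 4** (key step)
Reactants: 9 (E)-3-{5-[2,5-bis(methoxymethoxy)phenyl]furan-3-yl}prop-2-enal; 12 1,1-bis(tert-butyldimethylsilyloxy)-2-methylbuta-1,3-diene
Product: 14 (2E,5R)-5-{5-[2,5-bis(methoxymethoxy)phenyl]furan-3-yl}-2-methyl-7-oxohept-2-enoic acid, via silyl ester 13 (not isolated)
Conditions: 12 (2.0 equiv), (R)-2-[diphenyl(trimethylsilyloxy)methyl]pyrrolidine (20 mol %), 4-nitrophenol (20 mol %), H2O (2 equiv), CH2Cl2, −20 → 0 °C; then AcOH–THF–H2O (3:1:1), rt
Reagents that add atoms: water, O
Why: Proposed new method: an iminium-catalysed vinylogous Mukaiyama–Michael addition in which the nucleophile is the bis(silyl) dienediolate of a free carboxylic acid, so that the adduct is released directly as the (E)-2-methyl-2-enoic acid; the (R)-prolinol silyl ether condenses with 9 to the E-iminium ion whose one face is blocked by the CPh2(OSiMe3) group, the unsubstituted γ-CH2 terminus of 12 (its α-carbon is fully substituted and flanked by two silyloxy groups) adds to the β-carbon from the open Re face to set C5 as R, the silyl carboxonium ion passes one silyl group to water to leave silyl ester 13 with the new E-trisubstituted olefin, and hydrolysis of the enamine returns the aldehyde (oxygen from water) and the catalyst; the closest known reaction type is the prolinol-silyl-ether-catalysed vinylogous Mukaiyama–Michael addition of ester-derived acyclic silyl dienol ethers and of 2-silyloxyfurans to enals.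

**Step 5**
Reactants: 14 (2E,5R)-5-{5-[2,5-bis(methoxymethoxy)phenyl]furan-3-yl}-2-methyl-7-oxohept-2-enoic acid
Product: 15 (2E,5S)-5-{5-[2,5-bis(methoxymethoxy)phenyl]furan-3-yl}-2,8-dimethylnona-2,7-dienoic acid
Conditions: i-PrPPh3I (2.6 equiv), KN(SiMe3)2 (2.5 equiv), THF, 0 °C; then 14, −78 °C → rt; aq. citric acid work-up
Reagents that add atoms: isopropyltriphenylphosphonium iodide, CC(C)[P+](c1ccccc1)(c1ccccc1)c1ccccc1.[I-]
Why: Wittig olefination with the non-stabilised isopropylidene ylide converts the CH2CHO arm into the prenyl group while the acid rides through as its carboxylate (it takes up one extra equivalent of ylide, returned on acidic work-up), and C5 is not touched, its descriptor changing from R to S only because the two side arms swap CIP rank.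

**Step 6**
Reactants: 15 (2E,5S)-5-{5-[2,5-bis(methoxymethoxy)phenyl]furan-3-yl}-2,8-dimethylnona-2,7-dienoic acid
Product: 16 (2R,5R)-5-{5-[2,5-bis(methoxymethoxy)phenyl]furan-3-yl}-2,8-dimethylnon-7-enoic acid
Conditions: Ru(OAc)2[(R)-H8-BINAP] (1 mol %), H2 (4 atm), MeOH, 25 °C
Reagents that add atoms: none
Why: Carboxylate-directed asymmetric hydrogenation (Noyori-type divalent ruthenium diacetate with an atropisomeric bisphosphine) reduces only the C2=C3 bond that binds through the carboxylate, so the prenyl olefin, the furan and the MOM ethers survive, and the (R)-ligand is expected to give (2R) by analogy with tiglic acid and other (E)-2-methyl-2-alkenoic acids (the antipodal ligand is used if the sense proves opposite), the remote C5 centre having no say (its descriptor returns to R by the ranking change).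

**Step 7**
Reactants: 16 (2R,5R)-5-{5-[2,5-bis(methoxymethoxy)phenyl]furan-3-yl}-2,8-dimethylnon-7-enoic acid
Product: 17 (2R,5R)-5-[5-(2,5-dihydroxyphenyl)furan-3-yl]-2,8-dimethylnon-7-enoic acid
Conditions: 2 M aq. HCl–THF (1:3), 40 °C, degassed, Ar
Reagents that add atoms: none
Why: Specific-acid hydrolysis of the two aryl methoxymethyl acetals (O-protonation, loss of the methoxymethyl cation, capture by water) frees the hydroquinone under dilute, oxygen-free conditions that neither protonate the trisubstituted olefin nor enolise C2, so both stereocentres reach the target unchanged.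

**Compound list**

1 | 1,4-bis(methoxymethoxy)benzene | COCOc1ccc(OCOC)cc1 | starting material
2 | 2,4-dibromofuran | Brc1coc(Br)c1 | starting material
3 | [2,5-bis(methoxymethoxy)phenyl]lithium | [Li]c1cc(OCOC)ccc1OCOC | intermediate
4 | [2,5-bis(methoxymethoxy)phenyl]zinc chloride | Cl[Zn]c1cc(OCOC)ccc1OCOC | intermediate
5 | 2-[2,5-bis(methoxymethoxy)phenyl]-4-bromofuran | Brc1coc(-c2cc(OCOC)ccc2OCOC)c1 | intermediate
6 | (E)-3-(dimethylamino)prop-2-enal | CN(C)/C=C/C=O | starting material
7 | {5-[2,5-bis(methoxymethoxy)phenyl]furan-3-yl}lithium | [Li]c1coc(-c2cc(OCOC)ccc2OCOC)c1 | intermediate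
8 | lithium (E)-1-{5-[2,5-bis(methoxymethoxy)phenyl]furan-3-yl}-3-(dimethylamino)prop-2-en-1-olate, racemic at the carbinol carbon | [Li]OC(/C=C/N(C)C)c1coc(-c2cc(OCOC)ccc2OCOC)c1 | intermediate
9 | (E)-3-{5-[2,5-bis(methoxymethoxy)phenyl]furan-3-yl}prop-2-enal | O=C/C=C/c1coc(-c2cc(OCOC)ccc2OCOC)c1 | intermediate
10 | tiglic acid, (E)-2-methylbut-2-enoic acid | C/C=C(\C)C(=O)O | starting material
11 | dilithium 2-methylbuta-1,3-diene-1,1-diolate | [Li]OC(O[Li])=C(C)C=C | intermediate
12 | 1,1-bis(tert-butyldimethylsilyloxy)-2-methylbuta-1,3-diene | C=CC(C)=C(O[Si](C)(C)C(C)(C)C)O[Si](C)(C)C(C)(C)C | intermediate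
13 | tert-butyldimethylsilyl (2E,5R)-5-{5-[2,5-bis(methoxymethoxy)phenyl]furan-3-yl}-2-methyl-7-oxohept-2-enoate | O=CC[C@@H](C/C=C(\C)C(=O)O[Si](C)(C)C(C)(C)C)c1coc(-c2cc(OCOC)ccc2OCOC)c1 | intermediate
14 | (2E,5R)-5-{5-[2,5-bis(methoxymethoxy)phenyl]furan-3-yl}-2-methyl-7-oxohept-2-enoic acid | O=CC[C@@H](C/C=C(\C)C(=O)O)c1coc(-c2cc(OCOC)ccc2OCOC)c1 | intermediate
15 | (2E,5S)-5-{5-[2,5-bis(methoxymethoxy)phenyl]furan-3-yl}-2,8-dimethylnona-2,7-dienoic acid | CC(C)=CC[C@@H](C/C=C(\C)C(=O)O)c1coc(-c2cc(OCOC)ccc2OCOC)c1 | intermediate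
16 | (2R,5R)-5-{5-[2,5-bis(methoxymethoxy)phenyl]furan-3-yl}-2,8-dimethylnon-7-enoic acid | CC(C)=CC[C@@H](CC[C@@H](C)C(=O)O)c1coc(-c2cc(OCOC)ccc2OCOC)c1 | intermediate
17 | (2R,5R)-5-[5-(2,5-dihydroxyphenyl)furan-3-yl]-2,8-dimethylnon-7-enoic acid | CC(C)=CC[C@@H](CC[C@@H](C)C(=O)O)c1coc(-c2cc(O)ccc2O)c1 | target

**Step count and risks**

Total steps: 7. Longest linear sequence: 6 (steps 1, 2, 4, 5, 6, 7; step 3 is a one-step side branch).

The three steps most likely to fail:

Step 4 (the proposed new step). The risks are protodesilylation of 12 by water or the acid co-catalyst before C–C bond formation, and sluggish turnover with the electron-rich furyl enal. The fallback uses the established ester variant and sets out from 9. Methyl tiglate is converted with LiN(i-Pr)2 and TBSCl (THF–DMPU, −78 °C) into tert-butyl[(1-methoxy-2-methylbuta-1,3-dien-1-yl)oxy]dimethylsilane F1. F1 adds to 9 under the same prolinol silyl ether and 4-nitrophenol conditions to give methyl (2E,5R)-5-{5-[2,5-bis(methoxymethoxy)phenyl]furan-3-yl}-2-methyl-7-oxohept-2-enoate F2. Wittig isopropylidenation as in step 5 (1.3 equiv of ylide) gives methyl (2E,5S)-5-{5-[2,5-bis(methoxymethoxy)phenyl]furan-3-yl}-2,8-dimethylnona-2,7-dienoate F3. Saponification (LiOH, THF–MeOH–H2O, 40 °C) comes back to the route at 15, at the cost of one extra step.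

Step 2. The risks are migration of lithium to the furan α-position or halogen scrambling before trapping, competing MOM-directed lithiation, and incomplete elimination of dimethylamine. The fallback avoids organolithium chemistry and sets out from 5. Suzuki–Miyaura coupling with commercial (E)-2-(3,3-diethoxyprop-1-en-1-yl)-4,4,5,5-tetramethyl-1,3,2-dioxaborolane (Pd(dppf)Cl2, K3PO4, dioxane–H2O, 80 °C) gives 2-[2,5-bis(methoxymethoxy)phenyl]-4-[(E)-3,3-diethoxyprop-1-en-1-yl]furan F4. Brief hydrolysis of the acetal (0.5 M aq. HCl–THF, 0 °C) comes back to the route at 9.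

Step 7. The risks are protonation of the prenyl olefin (hydration, or cyclisation of the tertiary cation onto furan C5) and acid opening of the furan. The fallback replaces Brønsted-acid hydrolysis by non-protic silyl exchange and sets out from 16. TMSOTf and 2,2′-bipyridyl (CH2Cl2, 0 °C → rt) convert both aryl MOM ethers into aryl silyl ethers and the acid into its silyl ester, giving trimethylsilyl (2R,5R)-5-{5-[2,5-bis(trimethylsilyloxy)phenyl]furan-3-yl}-2,8-dimethylnon-7-enoate F5. Neutral solvolysis (MeOH–H2O, rt, Ar) comes back to the route at 17.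

**Further compounds**

F1 | step 4 | tert-butyl[(1-methoxy-2-methylbuta-1,3-dien-1-yl)oxy]dimethylsilane | C=CC(C)=C(OC)O[Si](C)(C)C(C)(C)C
F2 | step 4 | methyl (2E,5R)-5-{5-[2,5-bis(methoxymethoxy)phenyl]furan-3-yl}-2-methyl-7-oxohept-2-enoate | O=CC[C@@H](C/C=C(\C)C(=O)OC)c1coc(-c2cc(OCOC)ccc2OCOC)c1
F3 | step 4 | methyl (2E,5S)-5-{5-[2,5-bis(methoxymethoxy)phenyl]furan-3-yl}-2,8-dimethylnona-2,7-dienoate | CC(C)=CC[C@@H](C/C=C(\C)C(=O)OC)c1coc(-c2cc(OCOC)ccc2OCOC)c1
F4 | step 2 | 2-[2,5-bis(methoxymethoxy)phenyl]-4-[(E)-3,3-diethoxyprop-1-en-1-yl]furan | CCOC(OCC)/C=C/c1coc(-c2cc(OCOC)ccc2OCOC)c1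
F5 | step 7 | trimethylsilyl (2R,5R)-5-{5-[2,5-bis(trimethylsilyloxy)phenyl]furan-3-yl}-2,8-dimethylnon-7-enoate | CC(C)=CC[C@@H](CC[C@@H](C)C(=O)O[Si](C)(C)C)c1coc(-c2cc(O[Si](C)(C)C)ccc2O[Si](C)(C)C)c1
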